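**Retrosynthetic overview**

1. Target 27 is cut at the C7–CH2 bond (Mannich-type methylene bridge, last step) into dihydrobenzofuran 19 and pyrone 24; the pyrone ring is closed separately (step 15) from a β-keto ester dianion product.
2. The plan rests on ring A (benzene) and ring B (dihydrofuran) sharing the C3a–C7a bond, with ring A carrying oxygen at C4, C6 and C7a in alternation with carbon or hydrogen at C3a, C5 and C7. Ring A is therefore cut into three polarised alkynes: C3a≡C4 and C7≡C7a (both ynol ethers, tethered through C3–C2–O1 in diyne 15) and C5≡C6 (alkoxy ynone 11).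
3. One RhCl(PPh3)3 [2+2+2] step forms C7a–C3a, C4–C5 and C6–C7 and closes rings B and A together (15 + 11 → 16).
4. C2 (R) comes from epoxide 9 (hydrolytic kinetic resolution) and is not touched afterwards. The isopropenyl group is carried as a tertiary benzyl ether, because an allyl alkynyl ether would undergo [3,3] rearrangement and a silyl ether would migrate to the neighbouring alkoxide during ynol ether formation.
5. Both alkoxyalkyne units come from one batch of lithium alkoxyacetylide 10, made once from dichlorovinyl ether 3. Their oxygens carry 2-(trimethylsilyl)ethyl groups, so that the C4 and C6 phenols are freed by fluoride after the dehydration; a boron halide would open the allylic aryl ether O1–C2 once the isopropenyl group is in place.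

Key step: step 10

Remark: steps 7 and 8 draw on the same THF solution of 10 from step 6 and are run side by side, so 5 and 9 are in hand before step 6; such lithium alkoxyacetylide solutions should keep for some hours at or below −40 °C.

**Route**

Step 1
Reactants: 1 2-(trimethylsilyl)ethanol; 2 trichloroethylene
Product: 3 [2-{[(E)-1,2-dichloroethenyl]oxy}ethyl]trimethylsilane
Conditions: KH, THF, 0 °C; Cl2C=CHCl, −50 → 20 °C
Reagents that add atoms: none
Why: Dichlorovinyl ether synthesis from an alkoxide and trichloroethylene: the potassium alkoxide eliminates HCl to dichloroacetylene and adds anti to it, which should give the (E)-ether, the alkoxide being kept cold so that Peterson-type loss of ethene stays slow.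

Step 2
Reactants: 4 isobutyryl chloride
Product: 5 N-methoxy-N,2-dimethylpropanamide
Conditions: MeNH(OMe)·HCl, Et3N, CH2Cl2, 0 → 20 °C
Reagents that add atoms: N,O-dimethylhydroxylamine hydrochloride, CNOC.Cl
Why: N-Acylation of the hydroxylamine by the acid chloride gives the Weinreb amide, whose chelated adduct will stop the acetylide addition of step 7 at the ketone stage.

Step 3
Reactants: 6 2-methylbut-3-en-2-ol
Product: 7 {[(2-methylbut-3-en-2-yl)oxy]methyl}benzene
Conditions: NaH, THF/DMF, 0 °C; BnBr, Bu4NI (cat.), 20–50 °C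
Reagents that add atoms: benzyl bromide, BrCc1ccccc1
Why: Williamson etherification of the tertiary alkoxide (iodide catalysis); the benzyl group is chosen because it cannot migrate to the neighbouring alkoxide in step 9 and is removed in step 11 without touching the silylethyl ethers.

Step 4
Reactants: 7 {[(2-methylbut-3-en-2-yl)oxy]methyl}benzene
Product: 8 rac-2-[2-(benzyloxy)propan-2-yl]oxirane
Conditions: mCPBA, CH2Cl2, 20–40 °C
Reagents that add atoms: 3-chloroperbenzoic acid, OOC(=O)c1cccc(Cl)c1
Why: Prilezhaev epoxidation of the only alkene gives the racemic terminal epoxide; with the tertiary oxygen already protected no Payne rearrangement can occur.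

Step 5
Reactants: 8 rac-2-[2-(benzyloxy)propan-2-yl]oxirane
Product: 9 (2R)-2-[2-(benzyloxy)propan-2-yl]oxirane
Conditions: (S,S)-(salen)Co(OAc) (trivalent cobalt; salen = N,N'-bis(3,5-di-tert-butylsalicylidene)cyclohexane-1,2-diamine dianion; 1–2 mol%), H2O (0.55 equiv), THF, 0 → 20 °C
Reagents that add atoms: none
Why: Jacobsen hydrolytic kinetic resolution: the (S,S)-catalyst should hydrolyse the (S)-epoxide to the diol and leave (R)-9, the same sense as for epichlorohydrin and glycidyl ethers, whose substituent has the same CIP rank as here; this sets C2 of the target.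

Step 6
Reactants: 3 [2-{[(E)-1,2-dichloroethenyl]oxy}ethyl]trimethylsilane
Product: 10 {[2-(trimethylsilyl)ethoxy]ethynyl}lithium, as a THF solution
Conditions: n-BuLi (2.05 equiv), THF, −78 → −40 °C; solution held at −78 °C and divided by cannula between steps 7 and 8
Reagents that add atoms: n-butyllithium, [Li]CCCC
Why: Conversion of a 1,2-dichlorovinyl ether into a lithium alkoxyacetylide: the first equivalent of n-BuLi removes HCl to give the chloroalkynyl ether and the second exchanges Cl for Li, and the acetylide is made in one batch because both the ketone synthesis of step 7 and the epoxide opening of step 8 take it as a cold solution.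

Step 7
Reactants: 10 {[2-(trimethylsilyl)ethoxy]ethynyl}lithium; 5 N-methoxy-N,2-dimethylpropanamide
Product: 11 4-methyl-1-[2-(trimethylsilyl)ethoxy]pent-1-yn-3-one
Conditions: 10 (THF solution, 1.2 equiv), then 5, THF, −78 → −20 °C; cold aq NH4Cl
Reagents that add atoms: none
Why: Weinreb ketone synthesis: the acetylide adds once to the amide and the chelated adduct collapses only on work-up, which should give the push-pull ynone without over-addition, a cold near-neutral quench avoiding hydration to the β-keto ester.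

Step 8
Reactants: 10 {[2-(trimethylsilyl)ethoxy]ethynyl}lithium; 9 (2R)-2-[2-(benzyloxy)propan-2-yl]oxirane
Product: 12 (3R)-2-(benzyloxy)-2-methyl-6-[2-(trimethylsilyl)ethoxy]hex-5-yn-3-ol
Conditions: 10 (THF solution, 1.5 equiv), BF3·OEt2, −78 °C; then 9, −78 °C; aq NaHCO3
Reagents that add atoms: none
Why: BF3-promoted SN2 opening of the terminal epoxide by the acetylide at the unhindered CH2 leaves the C–O bond of the stereocentre intact, so 12 keeps the R configuration, and the basic work-up prevents lactonisation of the homopropargylic ynol ether.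

Step 9
Reactants: 12 (3R)-2-(benzyloxy)-2-methyl-6-[2-(trimethylsilyl)ethoxy]hex-5-yn-3-ol; 2 trichloroethylene
Product: 15 [2-({(4R)-5-(benzyloxy)-4-(ethynyloxy)-5-methylhex-1-yn-1-yl}oxy)ethyl]trimethylsilane, via dichlorovinyl ether 13 (not isolated), via lithium acetylide 14 (not isolated)
Conditions: KH, THF, 0 °C; Cl2C=CHCl, −50 → 20 °C; n-BuLi (2.5 equiv), −78 → −40 °C; H2O, −78 °C
Reagents that add atoms: none
Why: One-pot ynol ether synthesis: the alkoxide adds to dichloroacetylene to give 13, n-BuLi converts it by dehydrochlorination and Cl–Li exchange into 14, and protonation gives the terminal ynol ether without involving the stereocentre.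

Step 10
Reactants: 15 [2-({(4R)-5-(benzyloxy)-4-(ethynyloxy)-5-methylhex-1-yn-1-yl}oxy)ethyl]trimethylsilane; 11 4-methyl-1-[2-(trimethylsilyl)ethoxy]pent-1-yn-3-one
Product: 16 1-{(2R)-2-[2-(benzyloxy)propan-2-yl]-4,6-bis[2-(trimethylsilyl)ethoxy]-2,3-dihydro-1-benzofuran-5-yl}-2-methylpropan-1-one
Conditions: RhCl(PPh3)3 (5–10 mol%), 11 (2–3 equiv), toluene, 20–40 °C, slow addition of 15
Reagents that add atoms: none
Why: Proposed new method: RhCl(PPh3)3 loses PPh3, binds the two ynol ether triple bonds of 15 and couples them oxidatively to a rhodacyclopentadiene of trivalent rhodium, which forms C3a–C7a and closes ring B as the five-membered ring of a 1,6-diyne held by the O1–C2–C3 tether; the closest known reaction type is the RhCl(PPh3)3 [2+2+2] of ynamide-tethered 1,6-diynes with alkynes to indolines, next to cyclotrimerisations of alkynyl ethers, but a bis(ynol ether) with an alkoxy ynone has not been shown. Ynone 11 then inserts into the Rh–C7 bond (forming C6–C7) and reductive elimination forms C4–C5, which closes ring A as the benzene ring and returns monovalent rhodium. No stereocentre is formed, and C2 lies outside the reacting atoms. The step needs the acyl-bearing carbon of 11 to become C5: C7 of the rhodacycle is the unsubstituted β-carbon of the O1 enol ether, hence its nucleophilic and least hindered terminus, and it should bond to the alkoxy-bearing carbon of 11, the electrophilic β-position of the push-pull ynone, which leaves rhodium on the acyl-bearing carbon as an oxa-π-allyl that then joins C4. Slow addition of 15 to an excess of 11 at 20–40 °C should hold back self-trimerisation and the retro-ene loss of ketene from the ynol ethers.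

Step 11
Reactants: 16 1-{(2R)-2-[2-(benzyloxy)propan-2-yl]-4,6-bis[2-(trimethylsilyl)ethoxy]-2,3-dihydro-1-benzofuran-5-yl}-2-methylpropan-1-one
Product: 17 1-{(2R)-2-(2-hydroxypropan-2-yl)-4,6-bis[2-(trimethylsilyl)ethoxy]-2,3-dihydro-1-benzofuran-5-yl}-2-methylpropan-1-one
Conditions: H2 (1 atm), Pd(OH)2/C, EtOAc, 20 °C
Reagents that add atoms: none
Why: Hydrogenolysis of the benzyl ether frees the tertiary alcohol, while the hindered di-ortho-substituted aryl ketone and the silylethyl ethers should be inert.

Step 12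
Reactants: 17 1-{(2R)-2-(2-hydroxypropan-2-yl)-4,6-bis[2-(trimethylsilyl)ethoxy]-2,3-dihydro-1-benzofuran-5-yl}-2-methylpropan-1-one
Product: 18 2-methyl-1-{(2R)-2-(prop-1-en-2-yl)-4,6-bis[2-(trimethylsilyl)ethoxy]-2,3-dihydro-1-benzofuran-5-yl}propan-1-one
Conditions: methyl N-(triethylammoniosulfonyl)carbamate (Burgess reagent), toluene, 50–70 °C
Reagents that add atoms: none
Why: Burgess dehydration (syn Ei elimination of the sulfamate) should take one of the six methyl hydrogens in preference to the single C2–H, which is deactivated by O1, and so gives the isopropenyl group under neutral conditions with C2 untouched.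

Step 13
Reactants: 18 2-methyl-1-{(2R)-2-(prop-1-en-2-yl)-4,6-bis[2-(trimethylsilyl)ethoxy]-2,3-dihydro-1-benzofuran-5-yl}propan-1-one
Product: 19 1-[(2R)-4,6-dihydroxy-2-(prop-1-en-2-yl)-2,3-dihydro-1-benzofuran-5-yl]-2-methylpropan-1-one
Conditions: Bu4NF (5 equiv), THF, 50 °C; aq NH4Cl
Reagents that add atoms: none
Why: Fluoride attacks silicon and each 2-(trimethylsilyl)ethyl ether fragments to ethene, Me3SiF and an ortho-acyl phenoxide, a known aryl ether deprotection that avoids the Lewis acids that would open the allylic aryl ether O1–C2.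

Step 14
Reactants: 20 methyl 3-oxopentanoate; 21 N-methoxy-N-methylpropanamide
Product: 23 methyl 4-methyl-3,5-dioxoheptanoate, via keto ester dianion 22 (not isolated)
Conditions: NaH, THF, 0 °C; n-BuLi, −10 °C; then 21, −78 → 0 °C; aq HCl
Reagents that add atoms: none
Why: γ-Acylation of a β-keto ester dianion: the more reactive C4 carbanion attacks the Weinreb amide, whose stable adduct prevents a second addition.

Step 15
Reactants: 23 methyl 4-methyl-3,5-dioxoheptanoate
Product: 24 6-ethyl-4-hydroxy-5-methyl-2H-pyran-2-one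
Conditions: DBU, toluene, reflux
Reagents that add atoms: none
Why: Base-mediated enol lactonisation of the 3,5-diketo ester (attack of the C5 enol oxygen on the ester, loss of methanol) gives the 4-hydroxy-2-pyrone.

Step 16
Reactants: 24 6-ethyl-4-hydroxy-5-methyl-2H-pyran-2-one; 19 1-[(2R)-4,6-dihydroxy-2-(prop-1-en-2-yl)-2,3-dihydro-1-benzofuran-5-yl]-2-methylpropan-1-one
Product: 27 6-ethyl-4-hydroxy-3-{[(2R)-4,6-dihydroxy-5-(2-methylpropanoyl)-2-(prop-1-en-2-yl)-2,3-dihydro-1-benzofuran-7-yl]methyl}-5-methyl-2H-pyran-2-one, via pyrone Mannich base 25 (not isolated), via methylidene pyrandione 26 (not isolated)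
Conditions: 24, CH2=NMe2+ I− (1 equiv), MeCN, 20 °C; then 19, 40 °C
Reagents that add atoms: dimethyl(methylidene)ammonium iodide (Eschenmoser's salt), C=[N+](C)C.[I-]
Why: Mannich reaction at C3 of the pyrone gives 25, which loses dimethylamine to the methylidene dione 26, and the only free ring position of 19 (C7, ortho to the C6 phenol and to O1) adds to it in a Friedel–Crafts-type Michael addition, a methylene bridging known for acylphloroglucinols and 4-hydroxypyrones.

**Compound list**

1 | 2-(trimethylsilyl)ethanol | C[Si](C)(C)CCO | starting material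
2 | trichloroethylene | ClC=C(Cl)Cl | starting material
3 | [2-{[(E)-1,2-dichloroethenyl]oxy}ethyl]trimethylsilane | C[Si](C)(C)CCO/C(Cl)=C\Cl | intermediate
4 | isobutyryl chloride | CC(C)C(Cl)=O | starting material
5 | N-methoxy-N,2-dimethylpropanamide | CC(C)C(=O)N(C)OC | intermediate
6 | 2-methylbut-3-en-2-ol | C=CC(C)(C)O | starting material
7 | {[(2-methylbut-3-en-2-yl)oxy]methyl}benzene | C=CC(C)(C)OCc1ccccc1 | intermediate
8 | rac-2-[2-(benzyloxy)propan-2-yl]oxirane | CC(C)(OCc1ccccc1)C1CO1 | intermediate
9 | (2R)-2-[2-(benzyloxy)propan-2-yl]oxirane | CC(C)(OCc1ccccc1)[C@H]1CO1 | intermediate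
10 | {[2-(trimethylsilyl)ethoxy]ethynyl}lithium (THF solution from step 6, used directly in steps 7 and 8) | [Li]C#COCC[Si](C)(C)C | intermediate
11 | 4-methyl-1-[2-(trimethylsilyl)ethoxy]pent-1-yn-3-one | CC(C)C(=O)C#COCC[Si](C)(C)C | intermediate
12 | (3R)-2-(benzyloxy)-2-methyl-6-[2-(trimethylsilyl)ethoxy]hex-5-yn-3-ol | CC(C)(OCc1ccccc1)[C@H](O)CC#COCC[Si](C)(C)C | intermediate
13 | [2-({(4R)-5-(benzyloxy)-4-{[(E)-1,2-dichloroethenyl]oxy}-5-methylhex-1-yn-1-yl}oxy)ethyl]trimethylsilane (formed in the flask, not isolated) | CC(C)(OCc1ccccc1)[C@H](O/C(Cl)=C\Cl)CC#COCC[Si](C)(C)C | intermediate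
14 | ({[(3R)-2-(benzyloxy)-2-methyl-6-[2-(trimethylsilyl)ethoxy]hex-5-yn-3-yl]oxy}ethynyl)lithium (formed in the flask, not isolated) | CC(C)(OCc1ccccc1)[C@H](OC#C[Li])CC#COCC[Si](C)(C)C | intermediate
15 | [2-({(4R)-5-(benzyloxy)-4-(ethynyloxy)-5-methylhex-1-yn-1-yl}oxy)ethyl]trimethylsilane (O1-tethered bis(ynol ether) diyne) | CC(C)(OCc1ccccc1)[C@H](OC#C)CC#COCC[Si](C)(C)C | intermediate
16 | 1-{(2R)-2-[2-(benzyloxy)propan-2-yl]-4,6-bis[2-(trimethylsilyl)ethoxy]-2,3-dihydro-1-benzofuran-5-yl}-2-methylpropan-1-one | CC(C)(OCc1ccccc1)[C@H]1Cc2c(OCC[Si](C)(C)C)c(C(=O)C(C)C)c(OCC[Si](C)(C)C)cc2O1 | intermediate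
17 | 1-{(2R)-2-(2-hydroxypropan-2-yl)-4,6-bis[2-(trimethylsilyl)ethoxy]-2,3-dihydro-1-benzofuran-5-yl}-2-methylpropan-1-one | CC(C)(O)[C@H]1Cc2c(OCC[Si](C)(C)C)c(C(=O)C(C)C)c(OCC[Si](C)(C)C)cc2O1 | intermediate
18 | 2-methyl-1-{(2R)-2-(prop-1-en-2-yl)-4,6-bis[2-(trimethylsilyl)ethoxy]-2,3-dihydro-1-benzofuran-5-yl}propan-1-one | C=C(C)[C@H]1Cc2c(OCC[Si](C)(C)C)c(C(=O)C(C)C)c(OCC[Si](C)(C)C)cc2O1 | intermediate
19 | 1-[(2R)-4,6-dihydroxy-2-(prop-1-en-2-yl)-2,3-dihydro-1-benzofuran-5-yl]-2-methylpropan-1-one | C=C(C)[C@H]1Cc2c(O)c(C(=O)C(C)C)c(O)cc2O1 | intermediate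
20 | methyl 3-oxopentanoate | CCC(=O)CC(=O)OC | starting material
21 | N-methoxy-N-methylpropanamide | CCC(=O)N(C)OC | starting material
22 | sodium lithium dianion of methyl 3-oxopentanoate (formed in the flask, not isolated) | C[CH-]C(=O)[CH-]C(=O)OC.[Li+].[Na+] | intermediate
23 | methyl 4-methyl-3,5-dioxoheptanoate | CCC(=O)C(C)C(=O)CC(=O)OC | intermediate
24 | 6-ethyl-4-hydroxy-5-methyl-2H-pyran-2-one | CCc1oc(=O)cc(O)c1C | intermediate
25 | 3-[(dimethylamino)methyl]-6-ethyl-4-hydroxy-5-methyl-2H-pyran-2-one (formed in the flask, not isolated) | CCc1oc(=O)c(CN(C)C)c(O)c1C | intermediate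
26 | 6-ethyl-5-methyl-3-methylidene-2H-pyran-2,4(3H)-dione (formed in the flask, not isolated) | CCC1=C(C)C(=O)C(=C)C(=O)O1 | intermediate
27 | 6-ethyl-4-hydroxy-3-{[(2R)-4,6-dihydroxy-5-(2-methylpropanoyl)-2-(prop-1-en-2-yl)-2,3-dihydro-1-benzofuran-7-yl]methyl}-5-methyl-2H-pyran-2-one (CNP0206652.1) | C=C(C)[C@H]1Cc2c(O)c(C(=O)C(C)C)c(O)c(Cc3c(O)c(C)c(CC)oc3=O)c2O1 | target

**Step count**

Total steps: 16. Longest linear sequence: 10 steps (steps 3, 4, 5, 8, 9, 10, 11, 12, 13 and 16).

**Steps most likely to fail**

1. Step 10. What may go wrong: insertion of the ynone in the reverse sense (acyl carbon bonding to C7), self-trimerisation of either alkyne, conjugate addition of liberated PPh3 to the ynone, or thermal loss of ketene from the ynol ethers before the catalyst turns over. The fallback uses classical arene chemistry, sets out from epoxide 9 and amide 5 and comes back to the route at 16. 1,3,5-Trifluorobenzene would be lithiated (n-BuLi, THF, −78 °C) to 2,4,6-trifluorophenyllithium F1, which with BF3·OEt2 would open 9 at its CH2 to (2R)-3-(benzyloxy)-3-methyl-1-(2,4,6-trifluorophenyl)butan-2-ol F2. NaH in DMF at 60–80 °C would close ring B by intramolecular SNAr to (2R)-2-[2-(benzyloxy)propan-2-yl]-4,6-difluoro-2,3-dihydro-1-benzofuran F3. Deprotonation between the two fluorines (n-BuLi, THF, −78 °C) would give {(2R)-2-[2-(benzyloxy)propan-2-yl]-4,6-difluoro-2,3-dihydro-1-benzofuran-5-yl}lithium F4, and acylation with 5 would give 1-{(2R)-2-[2-(benzyloxy)propan-2-yl]-4,6-difluoro-2,3-dihydro-1-benzofuran-5-yl}-2-methylpropan-1-one F5. Displacement of both fluorines, each ortho to the ketone, by sodium 2-(trimethylsilyl)ethoxide (from 1 and NaH, THF/DMF, 20–60 °C) would then give 16.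

2. Step 9. What may go wrong: sluggish addition of the hindered secondary alkoxide, which sits next to a quaternary carbon, to dichloroacetylene, or attack of KH or n-BuLi on the ynol ether already present (propargylic deprotonation followed by β-elimination). The fallback sets out from 12 and comes back to the route at 15 through 14, and forms no alkoxide. Alcohol 12 would be formylated (formic acetic anhydride, pyridine, 0 °C) to (3R)-2-(benzyloxy)-2-methyl-6-[2-(trimethylsilyl)ethoxy]hex-5-yn-3-yl formate F6. Ramirez-type dibromo-olefination of the formate carbonyl (CBr4, PPh3, CH2Cl2) would give [2-({(4R)-5-(benzyloxy)-4-[(2,2-dibromoethenyl)oxy]-5-methylhex-1-yn-1-yl}oxy)ethyl]trimethylsilane F7. n-BuLi (2.2 equiv, THF, −78 °C) would convert F7 by a Fritsch–Buttenberg–Wiechell-type rearrangement into acetylide 14, and water would give 15.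

3. Step 16. What may go wrong: self-coupling of the pyrone through the methylidene dione (methylene-bis-pyrone formation) faster than attack by C7 of 19, or acid-promoted opening of the allylic aryl ether by the ammonium iodide that forms. The fallback sets out from 19 and comes back to the route at 27, with the one-carbon unit placed on the arene first. Compound 19 and dimethyl(methylidene)ammonium iodide (CH2Cl2, 0–20 °C, then aq NaHCO3) would give 1-{(2R)-7-[(dimethylamino)methyl]-4,6-dihydroxy-2-(prop-1-en-2-yl)-2,3-dihydro-1-benzofuran-5-yl}-2-methylpropan-1-one F8. Heating F8 with 24 in dioxane (80–100 °C) would expel dimethylamine to the ortho-quinone methide (2R)-4-hydroxy-7-methylidene-5-(2-methylpropanoyl)-2-(prop-1-en-2-yl)-2,3-dihydro-1-benzofuran-6(7H)-one F9, which 24 would trap at its C3 to give 27.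

**Further compounds**

F1 | step 10 | 2,4,6-trifluorophenyllithium | [Li]c1c(F)cc(F)cc1F
F2 | step 10 | (2R)-3-(benzyloxy)-3-methyl-1-(2,4,6-trifluorophenyl)butan-2-ol | CC(C)(OCc1ccccc1)[C@H](O)Cc1c(F)cc(F)cc1F
F3 | step 10 | (2R)-2-[2-(benzyloxy)propan-2-yl]-4,6-difluoro-2,3-dihydro-1-benzofuran | CC(C)(OCc1ccccc1)[C@H]1Cc2c(F)cc(F)cc2O1
F4 | step 10 | {(2R)-2-[2-(benzyloxy)propan-2-yl]-4,6-difluoro-2,3-dihydro-1-benzofuran-5-yl}lithium | CC(C)(OCc1ccccc1)[C@H]1Cc2c(F)c([Li])c(F)cc2O1
F5 | step 10 | 1-{(2R)-2-[2-(benzyloxy)propan-2-yl]-4,6-difluoro-2,3-dihydro-1-benzofuran-5-yl}-2-methylpropan-1-one | CC(C)(OCc1ccccc1)[C@H]1Cc2c(F)c(C(=O)C(C)C)c(F)cc2O1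
F6 | step 9 | (3R)-2-(benzyloxy)-2-methyl-6-[2-(trimethylsilyl)ethoxy]hex-5-yn-3-yl formate | CC(C)(OCc1ccccc1)[C@H](OC=O)CC#COCC[Si](C)(C)C
F7 | step 9 | [2-({(4R)-5-(benzyloxy)-4-[(2,2-dibromoethenyl)oxy]-5-methylhex-1-yn-1-yl}oxy)ethyl]trimethylsilane | CC(C)(OCc1ccccc1)[C@H](OC=C(Br)Br)CC#COCC[Si](C)(C)C
F8 | step 16 | 1-{(2R)-7-[(dimethylamino)methyl]-4,6-dihydroxy-2-(prop-1-en-2-yl)-2,3-dihydro-1-benzofuran-5-yl}-2-methylpropan-1-one | C=C(C)[C@H]1Cc2c(O)c(C(=O)C(C)C)c(O)c(CN(C)C)c2O1
F9 | step 16 | (2R)-4-hydroxy-7-methylidene-5-(2-methylpropanoyl)-2-(prop-1-en-2-yl)-2,3-dihydro-1-benzofuran-6(7H)-one | C=C(C)[C@H]1CC2=C(O1)C(=C)C(=O)C(C(=O)C(C)C)=C2O
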